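**Remark on the chemistry.** The target has no stereocentre and no stereogenic double bond (the prenyl alkene carries two identical methyl groups), so the route needs no stereocontrol. Locants O1 to C8a and primed locants for ring B are those of the 3-aryl-2H-chromen-2-one and are used for the corresponding atoms of all precursors.

## Analysis of the target

- The target (15) is a 3-aryl-2H-chromen-2-one: benzo ring A is fused through C4a and C8a to an α-pyranone (O1, C2=O, C3, C4–H), and C3 carries a 2,4-dihydroxyphenyl ring B.
- Ring A has a phloroglucinol pattern of oxygens: C5 (free OH), C7 (OMe) and C8a (lactone oxygen O1). The prenyl chain sits on C6 between the C5 and C7 oxygens, and only C8 carries hydrogen.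
- The problem is purely constitutional. Its centre is C4a, which lies between two oxygen-bearing carbons, C5 and C8a.
- The synthesis must make the C8a oxygen (next to C8–H) the lactone oxygen and leave the C5 oxygen (next to the prenyl group) as a free phenol. Closure the other way gives the 8-prenyl isomer.
- The three phenols must end free beside an untouched 7-OMe, so late demethylation is not an option.
- The prenyl alkene is the most sensitive group: acid closes it onto the 5-OH as a chroman ether, and hydrogenation or electrophilic halogen destroys it. Protecting groups must therefore leave without acid, hydrogen or strong Lewis acid.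
- The electron-rich phenols are oxidation-prone, and the lactone opens reversibly in base.

## Retrosynthetic reasoning

**15 from 14.** The last operation only removes silicon: a triethylsilyl group on O5 and a triisopropylsilyl group on O4′. Both fall to fluoride in the flask of the key step, so nothing acidic or reductive touches the prenyl group.

**Key disconnection (14 to 7 + 10 + 11).** Four bonds of the pyranone ring are cut at once: C4a–C4 and C8a–O1 on two neighbouring carbons of ring A, plus C3–C4 and O1–C2.
- Ring A becomes the aryne 12, with the triple bond between C4a and C8a.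
- The C4–H carbon and O1 come from the formamide 11 (formyl carbon and carbonyl oxygen).
- C2, C3 and ring B come from the benzofuranone 10, whose ring oxygen is released as the 2′-OH.
- The cut is made here because the groups beside the triple bond are a silyloxy group on C5 and a hydrogen on C8. This polarises the aryne so that oxygen adds at C8a and carbon at C4a, which is the regiochemical decision that condensation routes leave open.
- Forward, the aryne must insert into the C=O bond of 11 to give the quinone methide 13. The enolate of 10 must then add, the C8a phenoxide must lactonise, and the amine fragment must leave.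

**12 from 7.** The aryne is released from the 3-hydroxy-2-silylaryl triflate 7 by base alone. The C5 hydroxyl triggers a 1,3 carbon-to-oxygen silyl shift from C4a, and the C4a anion expels the C8a triflate. The phenol that must be free in the target thus needs no protecting step, and it becomes a bulky silyl ether at the moment it has to direct and to stay out of the lactonisation.

**7 from 6.** The C8a–O triflate comes from the diol 6. Its two hydroxyls differ only in their second neighbour: the C8a–OH has C8–H, the C5–OH has the prenyl chain.

**6 from 1 via 5, 3 and 2, with 4.** Both carbon substituents are placed by directed ortho-metalation on mirror-symmetric intermediates, so neither metalation has a regiochemical choice.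
- In 2 the only position flanked by two carbamates becomes C4a–Si, giving 3.
- In 3 the two remaining positions are equivalent, and one takes the prenyl unit from 4, giving 5.
- The C5 and C8a oxygens become different only once the prenyl group is in place. Mild carbamate cleavage then gives 6.

**10 from 8 via 9.** Lactonisation of the arylacetic acid 8 ties up the 2′-oxygen as an activated aryl ester and makes C3 acidic enough for carbonate. Silylation of the remaining phenol of 9 gives 10.

## Alternatives that were turned down

**Alternative 1:** (textbook) Cut C3=C4 and O1–C2.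
- Forward step: Perkin–Oglialoro condensation of 2,6-dihydroxy-4-methoxy-3-prenylbenzaldehyde A1 with the arylacetic acid 8 in hot acetic anhydride and base, then deacetylation.
- Reason for rejection: A1 has two hydroxyls ortho to the aldehyde, and either can lactonise, giving 15 or the 8-prenyl isomer A2. The only difference between them is a prenyl or a hydrogen neighbour, which is no mechanistic bias.
- A1 itself needs a C-prenylation of a phloroglucinaldehyde ether with the same ambiguity plus O-alkylation. The route is short on paper, but its regiochemistry would be settled by separation, not by design.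

**Alternative 2:** Cut C3–C1′.
- Forward step: Suzuki–Miyaura coupling of the 3-bromocoumarin A3 with the boronic acid A4, then acetal removal.
- Reason for rejection: it forms only the easiest bond of the molecule. A3 still contains the whole ring A problem and would have to come from A1-type chemistry.
- Bromination at C3 has to compete with the prenyl alkene and an activated phenol ring, and the acetals must leave under acid next to the prenyl/5-OH pair. It is longer and solves nothing.

**Alternative 3:** Cut C4–C4a and O1–C2 (ring closure at carbon, Pechmann type).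
- Forward step: acid-mediated condensation of the prenylated resorcinol A5 with the formylacetate A6.
- Reason for rejection: A5 has two hydroxyls that can be acylated and two free ring carbons that can attack, so several coumarins are possible with no control element.
- The acid needed for the Friedel–Crafts closure is the condition that closes the prenyl chain onto its neighbouring hydroxyl. A5 would also come from an unselective C-prenylation of 1.

Key step: step 8

## Route

**Step 1**
Reactants: 1 5-methoxybenzene-1,3-diol
Product: 2 5-methoxy-1,3-phenylene bis(N-isopropylcarbamate)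
Conditions: i-PrNCO (2.4 equiv), Et3N (0.2 equiv), CH2Cl2, rt
Reagents that add atoms: isopropyl isocyanate, CC(C)N=C=O
Why: Base-catalysed addition of both phenols to the isocyanate; the N–H carbamate is chosen because, once N-silylated in the flask, it is a strong director for ortho-metalation and is later cleaved under mild amine conditions that spare a C–Si bond.

**Step 2**
Reactants: 2 5-methoxy-1,3-phenylene bis(N-isopropylcarbamate)
Product: 3 5-methoxy-2-(triethylsilyl)-1,3-phenylene bis(N-isopropylcarbamate)
Conditions: TMEDA, Me3SiOTf (2.2 equiv), Et2O, 0 °C → rt; TMEDA, n-BuLi (3.4 equiv), −78 °C; Et3SiCl, −78 °C → rt; aq. NaHSO4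
Reagents that add atoms: chlorotriethylsilane, CC[Si](Cl)(CC)CC
Why: Directed ortho-metalation: after transient N-silylation, n-BuLi/TMEDA removes the proton at C2, the only position flanked by both carbamates, and Et3SiCl traps the aryllithium at −78 °C before an anionic ortho-Fries shift can set in. The product keeps the mirror symmetry of 2.

**Step 3**
Reactants: 3 5-methoxy-2-(triethylsilyl)-1,3-phenylene bis(N-isopropylcarbamate); 4 1-bromo-3-methylbut-2-ene (prenyl bromide)
Product: 5 5-methoxy-4-(3-methylbut-2-en-1-yl)-2-(triethylsilyl)-1,3-phenylene bis(N-isopropylcarbamate)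
Conditions: TMEDA, Me3SiOTf (2.2 equiv), Et2O, 0 °C → rt; TMEDA, n-BuLi (3.3 equiv), −78 °C; CuBr·SMe2 (1.2 equiv), −78 °C; 4 (1.5 equiv), −78 → 0 °C; aq. NaHSO4
Reagents that add atoms: none
Why: Second directed ortho-metalation at one of the two equivalent positions between a carbamate and the methoxy group, then transmetalation to the arylcopper and SN2 allylation at the primary carbon of 4. The prenyl group is introduced after the silyl group so that no benzylic, allylic C–H is present during a lithiation.

**Step 4**
Reactants: 5 5-methoxy-4-(3-methylbut-2-en-1-yl)-2-(triethylsilyl)-1,3-phenylene bis(N-isopropylcarbamate)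
Product: 6 5-methoxy-4-(3-methylbut-2-en-1-yl)-2-(triethylsilyl)benzene-1,3-diol
Conditions: Et2NH (6 equiv), DBU (3 equiv), MeCN, 40 °C; pH 7 buffer work-up
Reagents that add atoms: none
Why: E1cB cleavage of the N–H aryl carbamates: DBU removes N–H, the phenoxide leaves, and Et2NH scavenges the isocyanate as a urea. The basic conditions and buffered work-up should spare the prenyl group and avoid protodesilylation of the electron-rich arylsilane.

**Step 5**
Reactants: 6 5-methoxy-4-(3-methylbut-2-en-1-yl)-2-(triethylsilyl)benzene-1,3-diol
Product: 7 3-hydroxy-5-methoxy-4-(3-methylbut-2-en-1-yl)-2-(triethylsilyl)phenyl trifluoromethanesulfonate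
Conditions: PhNTf2 (1.0 equiv), Et3N (1.1 equiv), CH2Cl2, −20 → 0 °C
Reagents that add atoms: N-phenylbis(trifluoromethanesulfonimide), O=S(=O)(N(c1ccccc1)S(=O)(=O)C(F)(F)F)C(F)(F)F
Why: Sulfonyl transfer to the less hindered and slightly more acidic hydroxyl: the C1–OH of 6 has an ortho hydrogen, whereas the C3–OH is wedged between SiEt3 and the prenyl chain, so one equivalent of the bulky triflimide should select the former. A weak amine base in CH2Cl2 at low temperature should not trigger the silyl shift of the product.

**Step 6**
Reactants: 8 2-(2,4-dihydroxyphenyl)acetic acid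
Product: 9 6-hydroxybenzofuran-2(3H)-one
Conditions: p-TsOH·H2O (5 mol %), toluene, reflux, Dean–Stark
Reagents that add atoms: none
Why: Acid-catalysed lactonisation with azeotropic removal of water; only the ortho hydroxyl can reach the acid, so the five-membered aryl lactone forms selectively.

**Step 7**
Reactants: 9 6-hydroxybenzofuran-2(3H)-one
Product: 10 6-[(triisopropylsilyl)oxy]benzofuran-2(3H)-one
Conditions: i-Pr3SiOTf (1.05 equiv), 2,6-lutidine, CH2Cl2, −78 → 0 °C
Reagents that add atoms: triisopropylsilyl trifluoromethanesulfonate, CC(C)[Si](OS(=O)(=O)C(F)(F)F)(C(C)C)C(C)C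
Why: O-silylation of the phenol with a silyl triflate and a hindered non-nucleophilic base; the O–H reacts far faster than the lactone enolises. The bulky silyl ether should resist carbonate and phenoxides in step 8 and fall to fluoride.

**Step 8**
Reactants: 7 3-hydroxy-5-methoxy-4-(3-methylbut-2-en-1-yl)-2-(triethylsilyl)phenyl trifluoromethanesulfonate; 10 6-[(triisopropylsilyl)oxy]benzofuran-2(3H)-one; 11 N,N-dimethylformamide
Product: 15 3-(2,4-dihydroxyphenyl)-5-hydroxy-7-methoxy-6-(3-methylbut-2-en-1-yl)-2H-chromen-2-one, via silyloxyaryne 12 (not isolated), via aminomethylene quinone methide 13 (not isolated), via bis-silyl coumarin 14 (not isolated)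
Conditions: 10 (2 equiv), Cs2CO3 (3.5 equiv), 11 as solvent (0.05 M), slow addition of 7, rt → 50 °C; then Bu4NF (THF), 0 °C → rt; aq. NH4Cl
Reagents that add atoms: none
Why: Cs2CO3 deprotonates the C5 hydroxyl of 7, a 1,3 carbon-to-oxygen silyl shift (Brook type) moves SiEt3 from C4a to O5, and the C4a anion expels the neighbouring triflate to give aryne 12 with the triple bond between C4a and C8a. The carbonyl oxygen of 11 adds to C8a and the C4a anion closes on the iminium carbon (formal [2+2] to a four-membered benzoxete that opens at once), giving the quinone methide 13 with the future C4 on C4a and the future O1 on C8a. The cesium enolate of 10 adds to the aminomethylene carbon (C3–C4 bond), the C8a phenoxide closes the pyranone ring by 6-exo-trig acyl substitution at the lactone carbonyl (O1–C2 bond, releasing the benzofuranone oxygen as the 2′-phenoxide), and E1cB loss of Me2NH gives coumarin 14. The closest known reaction types are the three-component coupling of arynes, formamides and C–H acidic esters to coumarins, the base-triggered release of 3-silyloxyarynes from 3-hydroxy-2-silylaryl triflates, and the condensation of salicylaldehydes with benzofuran-2(3H)-ones to 3-(2-hydroxyphenyl)coumarins. The step needs regioselective addition to the aryne, and the O5 silyloxy group beside C4a secures it: its inductive pull stabilises the carbanion developing at C4a and distorts the aryne so that C8a is the electrophilic end, while the silyloxy/prenyl pair shields C4a and C8 carries only hydrogen. It also needs the right oxygen to lactonise, and this is secured because O5 is silylated in the same event that creates the aryne, leaving only the C8a phenoxide free. No stereocentre is formed. Bu4NF then removes both silyl groups in the same flask to give 15.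

## Compound list

1 | 5-methoxybenzene-1,3-diol | COc1cc(O)cc(O)c1 | starting material
2 | 5-methoxy-1,3-phenylene bis(N-isopropylcarbamate) | COc1cc(OC(=O)NC(C)C)cc(OC(=O)NC(C)C)c1 | intermediate
3 | 5-methoxy-2-(triethylsilyl)-1,3-phenylene bis(N-isopropylcarbamate) | COc1cc(OC(=O)NC(C)C)c([Si](CC)(CC)CC)c(OC(=O)NC(C)C)c1 | intermediate
4 | 1-bromo-3-methylbut-2-ene | CC(C)=CCBr | starting material
5 | 5-methoxy-4-(3-methylbut-2-en-1-yl)-2-(triethylsilyl)-1,3-phenylene bis(N-isopropylcarbamate) | COc1cc(OC(=O)NC(C)C)c([Si](CC)(CC)CC)c(OC(=O)NC(C)C)c1CC=C(C)C | intermediate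
6 | 5-methoxy-4-(3-methylbut-2-en-1-yl)-2-(triethylsilyl)benzene-1,3-diol | COc1cc(O)c([Si](CC)(CC)CC)c(O)c1CC=C(C)C | intermediate
7 | 3-hydroxy-5-methoxy-4-(3-methylbut-2-en-1-yl)-2-(triethylsilyl)phenyl trifluoromethanesulfonate | COc1cc(OS(=O)(=O)C(F)(F)F)c([Si](CC)(CC)CC)c(O)c1CC=C(C)C | intermediate
8 | 2-(2,4-dihydroxyphenyl)acetic acid | OC(=O)Cc1ccc(O)cc1O | starting material
9 | 6-hydroxybenzofuran-2(3H)-one | O=C1Cc2ccc(O)cc2O1 | intermediate
10 | 6-[(triisopropylsilyl)oxy]benzofuran-2(3H)-one | O=C1Cc2ccc(O[Si](C(C)C)(C(C)C)C(C)C)cc2O1 | intermediate
11 | N,N-dimethylformamide | CN(C)C=O | starting material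
12 | 5-methoxy-4-(3-methylbut-2-en-1-yl)-3-[(triethylsilyl)oxy]benzyne | C1#CC(O[Si](CC)(CC)CC)=C(CC=C(C)C)C(OC)=C1 | intermediate
13 | 6-[(dimethylamino)methylidene]-3-methoxy-4-(3-methylbut-2-en-1-yl)-5-[(triethylsilyl)oxy]cyclohexa-2,4-dien-1-one | CN(C)C=C1C(=O)C=C(OC)C(CC=C(C)C)=C1O[Si](CC)(CC)CC | intermediate
14 | 3-{2-hydroxy-4-[(triisopropylsilyl)oxy]phenyl}-7-methoxy-6-(3-methylbut-2-en-1-yl)-5-[(triethylsilyl)oxy]-2H-chromen-2-one | COc1cc2oc(=O)c(-c3ccc(O[Si](C(C)C)(C(C)C)C(C)C)cc3O)cc2c(O[Si](CC)(CC)CC)c1CC=C(C)C | intermediate
15 | 3-(2,4-dihydroxyphenyl)-5-hydroxy-7-methoxy-6-(3-methylbut-2-en-1-yl)-2H-chromen-2-one | COc1cc2oc(=O)c(-c3ccc(O)cc3O)cc2c(O)c1CC=C(C)C | target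

## Step count and risk

Total step count: 8. Longest linear sequence: 6 (steps 1, 2, 3, 4, 5 and 8); steps 6 and 7 form the short second branch.

**Step 8 (key step).**
- Most likely failures: capture of the aryne by the enolate, by phenoxides or by the amine set free, in place of the formamide solvent.
- A sluggish silyl migration with the triethylsilyl group would leave the enolate of 10 time to self-condense.
- Premature loss of the O5 silyl group would let the C5 phenoxide compete in the lactonisation and erode the regiochemistry.
- Fallback: a stepwise, fluoride-triggered variant with O5 protected, setting out from 7 and returning to the route at 15.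
  - Mitsunobu O-allylation of 7 (allyl alcohol, Ph3P, diisopropyl azodicarboxylate, THF, 0 °C; no free phenoxide) would give 3-(allyloxy)-5-methoxy-4-(3-methylbut-2-en-1-yl)-2-(triethylsilyl)phenyl trifluoromethanesulfonate F1, a conventional aryne precursor.
  - CsF in 11 followed by aqueous hydrolysis (the known aryne–formamide–water route to salicylaldehydes, with the same regiochemical argument) would give 2-(allyloxy)-6-hydroxy-4-methoxy-3-(3-methylbut-2-en-1-yl)benzaldehyde F2, in which only the C8a hydroxyl is free.
  - Et3N-mediated condensation of F2 with 10 (Knoevenagel condensation and transacylation) would give 5-(allyloxy)-3-{2-hydroxy-4-[(triisopropylsilyl)oxy]phenyl}-7-methoxy-6-(3-methylbut-2-en-1-yl)-2H-chromen-2-one F3.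
  - Bu4NF would give 5-(allyloxy)-3-(2,4-dihydroxyphenyl)-7-methoxy-6-(3-methylbut-2-en-1-yl)-2H-chromen-2-one F4.
  - Allyl transfer to morpholine with catalytic Pd(PPh3)4 (zerovalent palladium, which leaves the carbon-bound prenyl group alone) would return to the route at 15.

**Step 5.**
- Most likely failures: poor site selectivity between the two hydroxyls, double triflation, or premature aryne release if the product phenol is deprotonated.
- Fallback: protect both oxygens and unmask one, so that the triflation itself has no choice, setting out from 6 and returning at 7.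
  - Exhaustive silylation of 6 (t-BuMe2SiOTf, 2,6-lutidine) would give [5-methoxy-4-(3-methylbut-2-en-1-yl)-2-(triethylsilyl)-1,3-phenylene]bis(oxy)bis(tert-butyldimethylsilane) F5.
  - K2CO3 in MeOH at 0 °C should cleave the aryl silyl ether that has an ortho hydrogen much faster than the one buried between SiEt3 and prenyl, giving 3-[(tert-butyldimethylsilyl)oxy]-5-methoxy-4-(3-methylbut-2-en-1-yl)-2-(triethylsilyl)phenol F6. This step can be stopped, monitored and recycled by re-silylation.
  - Triflation of the single free hydroxyl (PhNTf2, Et3N) would give 3-[(tert-butyldimethylsilyl)oxy]-5-methoxy-4-(3-methylbut-2-en-1-yl)-2-(triethylsilyl)phenyl trifluoromethanesulfonate F7.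
  - KHF2 in MeOH (mildly acidic fluoride, no phenoxide and hence no silyl shift) would return to the route at 7.

**Step 3.**
- Most likely failures: SN2′ attack on 4 giving the branched 1,1-dimethylallyl chain, anionic ortho-Fries migration of a carbamoyl group on warming, or double metalation.
- Fallback: set out from 3 and return at 5. The same aryllithium/arylcopper is trapped with allyl bromide, for which both modes of attack give the same product, to give 4-allyl-5-methoxy-2-(triethylsilyl)-1,3-phenylene bis(N-isopropylcarbamate) F8. Cross-metathesis of F8 with 2-methylbut-2-ene (second-generation Grubbs catalyst, CH2Cl2, 40 °C) would convert the allyl into the prenyl group and return to the route at 5.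

## Further compounds

F1 | step 8 | 3-(allyloxy)-5-methoxy-4-(3-methylbut-2-en-1-yl)-2-(triethylsilyl)phenyl trifluoromethanesulfonate | COc1cc(OS(=O)(=O)C(F)(F)F)c([Si](CC)(CC)CC)c(OCC=C)c1CC=C(C)C
F2 | step 8 | 2-(allyloxy)-6-hydroxy-4-methoxy-3-(3-methylbut-2-en-1-yl)benzaldehyde | COc1cc(O)c(C=O)c(OCC=C)c1CC=C(C)C
F3 | step 8 | 5-(allyloxy)-3-{2-hydroxy-4-[(triisopropylsilyl)oxy]phenyl}-7-methoxy-6-(3-methylbut-2-en-1-yl)-2H-chromen-2-one | COc1cc2oc(=O)c(-c3ccc(O[Si](C(C)C)(C(C)C)C(C)C)cc3O)cc2c(OCC=C)c1CC=C(C)C
F4 | step 8 | 5-(allyloxy)-3-(2,4-dihydroxyphenyl)-7-methoxy-6-(3-methylbut-2-en-1-yl)-2H-chromen-2-one | COc1cc2oc(=O)c(-c3ccc(O)cc3O)cc2c(OCC=C)c1CC=C(C)C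
F5 | step 5 | [5-methoxy-4-(3-methylbut-2-en-1-yl)-2-(triethylsilyl)-1,3-phenylene]bis(oxy)bis(tert-butyldimethylsilane) | COc1cc(O[Si](C)(C)C(C)(C)C)c([Si](CC)(CC)CC)c(O[Si](C)(C)C(C)(C)C)c1CC=C(C)C
F6 | step 5 | 3-[(tert-butyldimethylsilyl)oxy]-5-methoxy-4-(3-methylbut-2-en-1-yl)-2-(triethylsilyl)phenol | COc1cc(O)c([Si](CC)(CC)CC)c(O[Si](C)(C)C(C)(C)C)c1CC=C(C)C
F7 | step 5 | 3-[(tert-butyldimethylsilyl)oxy]-5-methoxy-4-(3-methylbut-2-en-1-yl)-2-(triethylsilyl)phenyl trifluoromethanesulfonate | COc1cc(OS(=O)(=O)C(F)(F)F)c([Si](CC)(CC)CC)c(O[Si](C)(C)C(C)(C)C)c1CC=C(C)C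
F8 | step 3 | 4-allyl-5-methoxy-2-(triethylsilyl)-1,3-phenylene bis(N-isopropylcarbamate) | COc1cc(OC(=O)NC(C)C)c([Si](CC)(CC)CC)c(OC(=O)NC(C)C)c1CC=C
A1 | alternative 1 | 2,6-dihydroxy-4-methoxy-3-(3-methylbut-2-en-1-yl)benzaldehyde | COc1cc(O)c(C=O)c(O)c1CC=C(C)C
A2 | alternative 1 | 3-(2,4-dihydroxyphenyl)-5-hydroxy-7-methoxy-8-(3-methylbut-2-en-1-yl)-2H-chromen-2-one | COc1cc(O)c2cc(-c3ccc(O)cc3O)c(=O)oc2c1CC=C(C)C
A3 | alternative 2 | 3-bromo-5-hydroxy-7-methoxy-6-(3-methylbut-2-en-1-yl)-2H-chromen-2-one | COc1cc2oc(=O)c(Br)cc2c(O)c1CC=C(C)C
A4 | alternative 2 | [2,4-bis(methoxymethoxy)phenyl]boronic acid | COCOc1ccc(B(O)O)c(OCOC)c1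
A5 | alternative 3 | 5-methoxy-4-(3-methylbut-2-en-1-yl)benzene-1,3-diol | COc1cc(O)cc(O)c1CC=C(C)C
A6 | alternative 3 | ethyl 2-(2,4-diacetoxyphenyl)-3-oxopropanoate | CCOC(=O)C(C=O)c1ccc(OC(C)=O)cc1OC(C)=O
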